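**Plan**
1. Enabling feature: in the 1,2-dioxane ring (O1–O2–C3–C4–C5–C6) the carbons C3–C4–C5–C6 form one chain whose two ends hold the peroxide oxygens. An extra C3–C6 bond folds this chain into a cyclobutane, and O2 can later take the place of that bond.
2. Retrosynthetic cuts, in order: C8–C9 (metathesis, then saturation), C6–C7 (allylsilane on a peroxycarbenium ion), O4–C1 (lactone), C3–O2 and C6–O1 (O2 removed, C3–C6 restored), C6–CH3 (Grignard). Last, C3–C4 and C5–C6 are cut together (ketene plus chiral isopropenyl ether).
3. Forward order: cyclobutane (step 4), 1,2-dioxane (step 6), γ-lactone (step 7), nonyl chain in two pieces (steps 9 and 12), saturation (step 13).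
4. Stereochemistry: C4 comes from the 1-arylethyl auxiliary on the enol ether oxygen. C3 is lost at the radical stage and is rewritten from C4, because a tethered hydroperoxide can add to the butenolide only with cis fusion. C6 comes from axial allylation of the bicyclic peroxycarbenium ion, syn to pseudoaxial O4.
5. Safeguards: the auxiliary stays on O4 until O2 is inserted. A free 3-hydroxycyclobutanone would open by retro-aldol cleavage, and the all-cis 1,3-dimethylcyclobutane-1,3-diol with O4 and O6 both free is meso and would erase C4. A tert-butyl ester keeps the C6 alkoxide from lactonising.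

Key step: step 4

Numbering: plakortolide numbering is used for all intermediates (C1 lactone C=O, C2 CH2, C3 CH–O2, C4 C(CH3)–O4, C5 CH2, C6 C(CH3)–O1, C7 onward the chain). "Peroxylactone core" means the 1,2-dioxane fused at C3–C4 to the γ-lactone O4–C1(=O)–C2.

Assumption: the isopropenyl ether is taken to react through the rotamer in which the O–CH(CH3)Ar bond points away from the attacked CH2 terminus and the carbinol H lies in the enol ether plane. In that rotamer the aryl group of the auxiliary must cover the face leading to 4R. Both enantiomers of the alcohol are equally available, and experiment decides which is used.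

**Step 1**
Reactants: 1 enantiopure 1-(2,4,6-triisopropylphenyl)ethanol (the hand that gives 4S)
Product: 2 1-(2,4,6-triisopropylphenyl)ethyl acetate
Conditions: Ac2O, pyridine, DMAP (cat.), CH2Cl2, rt
Reagents that add atoms: acetic anhydride, CC(=O)OC(C)=O
Why: DMAP-catalysed O-acylation works on hindered secondary alcohols and does not touch the carbinol C–O bond, so the configuration is kept.

**Step 2**
Reactants: 2 1-(2,4,6-triisopropylphenyl)ethyl acetate
Product: 3 2-[1-(2,4,6-triisopropylphenyl)ethoxy]propene
Conditions: Cp2TiMe2, toluene, 65 °C, dark; filtration through basic Al2O3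
Reagents that add atoms: dimethyltitanocene Cp2TiMe2, C[Ti](C)(C1C=CC=C1)C1C=CC=C1
Why: Petasis methylenation turns the ester carbonyl into the 1,1-disubstituted enol ether through an oxatitanacyclobutane under non-acidic conditions that the product tolerates.

**Step 3**
Reactants: 4 4-tert-butoxy-4-oxobutanoic acid (mono-tert-butyl succinate)
Product: 5 tert-butyl 4-chloro-4-oxobutanoate
Conditions: (COCl)2, DMF (cat.), CH2Cl2, 0 °C → rt; evaporate, use crude
Reagents that add atoms: oxalyl chloride, O=C(Cl)C(=O)Cl
Why: acid chloride formation through the Vilsmeier-type chloroiminium salt is fast at low temperature and the HCl escapes as gas, so the tert-butyl ester should survive.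

**Step 4**
Reactants: 3 2-[1-(2,4,6-triisopropylphenyl)ethoxy]propene; 5 tert-butyl 4-chloro-4-oxobutanoate
Product: 7 tert-butyl 2-[(1S,2S)-2-methyl-4-oxo-2-{1-(2,4,6-triisopropylphenyl)ethoxy}cyclobutyl]acetate, via (tert-butoxycarbonylmethyl)ketene 6 (not isolated)
Conditions: 5 (2.5 equiv, syringe pump, 10 h) into 3, Et3N (3 equiv), toluene, 45 °C
Reagents that add atoms: none
Why: Et3N removes HCl from 5, and the resulting aldoketene 6 meets the enol ether in an orthogonal, concerted but strongly asynchronous [π2s+π2a] transition state, in which the nucleophilic CH2 terminus of 3 bonds to the ketene carbonyl carbon (C5–C6) ahead of the bond between the ketene α-carbon and the oxygen-bearing carbon (C3–C4). The closest known reaction type is the thermal [2+2] cycloaddition of ketenes made in situ from acid chlorides with alkyl enol ethers, which gives 3-alkoxycyclobutanones and is diastereoselective with 1-arylethyl enol ethers, most thoroughly for haloketenes. The cyclobutane is the only ring formed and closes by intermolecular cycloaddition, both σ-bonds arising in one kinetic step without a free zwitterion. C4 is controlled by the auxiliary, whose triisopropylphenyl group blocks one face of the enol ether in the rotamer named in the assumption; C3 is placed by the ketene approaching with its hydrogen toward the enol ether, stays epimerisable next to the ketone, and does not matter because step 6 makes it planar. Regioselectivity follows from the matched polarity of the partners, slow feeding of 5 keeps the stationary ketene concentration low so that cycloaddition stays ahead of dimerisation, and the apolar solvent disfavours proton transfer to an open C-acylation product.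

**Step 5**
Reactants: 7 the cyclobutanone of step 4
Product: 8 tert-butyl 2-[(1R,2S,4R)-4-hydroxy-2,4-dimethyl-2-{1-(2,4,6-triisopropylphenyl)ethoxy}cyclobutyl]acetate (C3 side chain, O4 and O6 all cis)
Conditions: MeMgBr (1.2 equiv), THF, −78 °C; aq. NH4Cl
Reagents that add atoms: methylmagnesium bromide, C[Mg]Br
Why: Grignard addition to the strained, poorly enolisable cyclobutanone outruns attack on the tert-butyl ester, as known for 3-alkoxycyclobutanones, and methyl should enter anti to the C3 side chain and the alkoxy group, although this C6 configuration is lost again in step 6.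

**Step 6**
Reactants: 8 the cyclobutanol of step 5
Product: 9 tert-butyl 2-[(4S)-6-hydroxy-4,6-dimethyl-4-{1-(2,4,6-triisopropylphenyl)ethoxy}-1,2-dioxan-3-yl]acetate (both C3 epimers; C6 anomers)
Conditions: Co(acac)2 (20 mol %), O2 (1 atm), MeCN, 45 °C
Reagents that add atoms: dioxygen, O=O
Why: in the cobalt-catalysed aerobic ring expansion of cyclobutanols to 1,2-dioxan-3-ols the O6 alkoxy radical cleaves the strained C6–C3 bond (secondary radical) rather than C6–C5 (primary radical), O2 is captured at C3 and the hydroperoxide closes on the new C6 methyl ketone; C4 is untouched, the planar C3 radical should take up O2 from both faces, and C6 is an equilibrating hemiketal, so neither of these two centres counts as set here.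

**Step 7**
Reactants: 9 the dioxanol of step 6
Product: 11 (4S)-6-methoxy-4,6-dimethyl peroxylactone core (both C3 epimers; C6 anomers), via 6-hydroxy peroxylactone 10 (not isolated)
Conditions: TFA–CH2Cl2 (1:4), 0 °C; evaporate; MeOH, CSA (10 mol %), 3 Å MS, rt
Reagents that add atoms: methanol, CO
Why: TFA ionises the benzylic C–O bond of the auxiliary and the tert-butyl ester (both E1), the freed γ-hydroxy acid lactonises, and acid-catalysed exchange with methanol turns the hemiketal into a base-stable peroxyketal; the C4–O4 bond is never broken, so C4 is retained.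

**Step 8**
Reactants: 11 the methoxy peroxylactone as C3 epimers
Product: 13 (3S,4S)-6-methoxy-4,6-dimethyl peroxylactone core with cis ring fusion (C6 anomers), via hydroperoxy butenolide 12 (not isolated)
Conditions: Et2NH (20 mol %), CF3CH2OH, rt
Reagents that add atoms: none
Why: Proposed new method: deprotonation at C2 expels the peroxide oxygen from C3 (E1cB) and gives butenolide 12, whose tethered α-methoxy hydroperoxide can re-add to C3 only from the face that carries the C5 arm, so both epimers of 11 should drain into the cis-fused 3S isomer while the acidic alcohol protonates the enolate before it can attack the O–O bond; the closest known reaction types are the amine-catalysed intramolecular oxa-Michael addition of α-alkoxy hydroperoxides to unsaturated esters in CF3CH2OH and the base-mediated retro-oxa-Michael/oxa-Michael equilibration of β-alkoxy carbonyl compounds.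

**Step 9**
Reactants: 13 the cis-fused methoxy peroxylactone
Product: 14 (3S,4S,6R)-6-allyl-4,6-dimethyl peroxylactone core
Conditions: allylSiMe3 (3 equiv), TMSOTf (0.3 equiv), CH2Cl2, −78 → −40 °C
Reagents that add atoms: allyltrimethylsilane, C=CC[Si](C)(C)C
Why: in this Hosomi–Sakurai allylation of a peroxyketal the peroxycarbenium half-chair with O4 pseudoaxial and both C4–CH3 and C3–C2 pseudoequatorial is attacked along the axial trajectory, which places allyl cis to O4 and C2 and sets 6R, whereas the flipped half-chair would require attack syn to an axial C4 methyl.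

**Step 10**
Reactants: 15 (4-bromophenoxy)(tert-butyl)dimethylsilane; 16 8-bromooct-1-ene
Product: 18 tert-butyldimethyl[4-(oct-7-en-1-yl)phenoxy]silane, via arylmagnesium bromide 17 (not isolated)
Conditions: Mg, THF, reflux; then 16, Li2CuCl4 (3 mol %), THF, 0 °C → rt
Reagents that add atoms: none
Why: copper-catalysed (Kochi-type) cross-coupling of an aryl Grignard reagent with a primary alkyl bromide is reliable and leaves the terminal alkene and the silyl ether untouched.

**Step 11**
Reactants: 18 the silyl ether of step 10
Product: 19 4-(oct-7-en-1-yl)phenol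
Conditions: TBAF, THF, 0 °C
Reagents that add atoms: none
Why: fluoride cleaves aryl silyl ethers rapidly, and doing it on the simple side chain spares the base-sensitive β-peroxy lactone a late deprotection.

**Step 12**
Reactants: 14 the allyl peroxylactone; 19 4-(oct-7-en-1-yl)phenol
Product: 20 (3S,4S,6R)-6-[(E)-9-(4-hydroxyphenyl)non-2-en-1-yl]-4,6-dimethyl peroxylactone core
Conditions: second-generation Grubbs catalyst (5 mol %), 19 (3 equiv), CH2Cl2, 40 °C
Reagents that add atoms: none
Why: olefin cross-metathesis of two unhindered terminal alkenes is driven by loss of ethene and by the excess of the cheap partner, tolerates dialkyl peroxides, lactones and phenols, and its alkene geometry is irrelevant to the next step.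

**Step 13**
Reactants: 20 the cross-metathesis product
Product: 21 plakortolide F
Conditions: KO2CN=NCO2K, AcOH, MeOH–CH2Cl2, 0 °C → rt
Reagents that add atoms: none
Why: diimide reduction transfers H2 to the C=C bond in a concerted way under mildly acidic conditions and leaves the O–O bond, the lactone, the arene and all three stereocentres untouched.

**Compound list**
1 | 1-(2,4,6-triisopropylphenyl)ethanol (auxiliary configuration not encoded in any SMILES) | CC(O)c1c(C(C)C)cc(C(C)C)cc1C(C)C | starting material
2 | 1-(2,4,6-triisopropylphenyl)ethyl acetate | CC(OC(C)=O)c1c(C(C)C)cc(C(C)C)cc1C(C)C | intermediate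
3 | 2-[1-(2,4,6-triisopropylphenyl)ethoxy]propene | C=C(C)OC(C)c1c(C(C)C)cc(C(C)C)cc1C(C)C | intermediate
4 | 4-tert-butoxy-4-oxobutanoic acid | CC(C)(C)OC(=O)CCC(=O)O | starting material
5 | tert-butyl 4-chloro-4-oxobutanoate | CC(C)(C)OC(=O)CCC(=O)Cl | intermediate
6 | (tert-butoxycarbonylmethyl)ketene (not isolated) | CC(C)(C)OC(=O)CC=C=O | intermediate
7 | tert-butyl 2-[(1S,2S)-2-methyl-4-oxo-2-{1-(2,4,6-triisopropylphenyl)ethoxy}cyclobutyl]acetate | CC(C)(C)OC(=O)C[C@@H]1C(=O)C[C@]1(C)OC(C)c1c(C(C)C)cc(C(C)C)cc1C(C)C | intermediate
8 | tert-butyl 2-[(1R,2S,4R)-4-hydroxy-2,4-dimethyl-2-{1-(2,4,6-triisopropylphenyl)ethoxy}cyclobutyl]acetate | CC(C)(C)OC(=O)C[C@@H]1[C@](C)(O)C[C@]1(C)OC(C)c1c(C(C)C)cc(C(C)C)cc1C(C)C | intermediate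
9 | tert-butyl 2-[(4S)-6-hydroxy-4,6-dimethyl-4-{1-(2,4,6-triisopropylphenyl)ethoxy}-1,2-dioxan-3-yl]acetate, C3 epimers and C6 anomers | CC(C)(C)OC(=O)CC1OOC(C)(O)C[C@]1(C)OC(C)c1c(C(C)C)cc(C(C)C)cc1C(C)C | intermediate
10 | (4S)-6-hydroxy-4,6-dimethyl peroxylactone core, C3 epimers and C6 anomers (not isolated) | CC1(O)C[C@]2(C)OC(=O)CC2OO1 | intermediate
11 | (4S)-6-methoxy-4,6-dimethyl peroxylactone core, C3 epimers and C6 anomers | COC1(C)C[C@]2(C)OC(=O)CC2OO1 | intermediate
12 | (S)-5-(2-hydroperoxy-2-methoxypropyl)-5-methylfuran-2(5H)-one (not isolated) | COC(C)(OO)C[C@]1(C)OC(=O)C=C1 | intermediate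
13 | (3S,4S)-6-methoxy-4,6-dimethyl peroxylactone core, cis-fused, C6 anomers | COC1(C)C[C@]2(C)OC(=O)C[C@@H]2OO1 | intermediate
14 | (3S,4S,6R)-6-allyl-4,6-dimethyl peroxylactone core | C[C@@]1(CC=C)C[C@]2(C)OC(=O)C[C@@H]2OO1 | intermediate
15 | (4-bromophenoxy)(tert-butyl)dimethylsilane | CC(C)(C)[Si](C)(C)Oc1ccc(Br)cc1 | starting material
16 | 8-bromooct-1-ene | C=CCCCCCCBr | starting material
17 | 4-(tert-butyldimethylsilyloxy)phenylmagnesium bromide (not isolated) | CC(C)(C)[Si](C)(C)Oc1ccc([Mg]Br)cc1 | intermediate
18 | tert-butyldimethyl[4-(oct-7-en-1-yl)phenoxy]silane | C=CCCCCCCc1ccc(O[Si](C)(C)C(C)(C)C)cc1 | intermediate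
19 | 4-(oct-7-en-1-yl)phenol | C=CCCCCCCc1ccc(O)cc1 | intermediate
20 | (3S,4S,6R)-6-[(E)-9-(4-hydroxyphenyl)non-2-en-1-yl]-4,6-dimethyl peroxylactone core | C[C@@]1(C/C=C/CCCCCCc2ccc(O)cc2)C[C@]2(C)OC(=O)C[C@@H]2OO1 | intermediate
21 | plakortolide F, (3S,4S,6R) | C[C@@]1(CCCCCCCCCc2ccc(O)cc2)C[C@]2(C)OC(=O)C[C@@H]2OO1 | target

**Totals.** 13 steps in all. The longest linear sequence is 10 steps (1, 2, 4, 5, 6, 7, 8, 9, 12, 13).

**Steps most likely to fail**

1. **Step 8.**
   - Risk: the retro-addition may be too slow for the trans-fused epimer, whose C3–O2 bond lies close to the plane of the lactone enolate. On long exposure to base the enolate may attack the O–O bond, or removal of the C3 hydrogen may cleave the peroxide.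
   - Fallback (known chemistry only), from 11 back to the route at 12. Zn/AcOH cleaves the O–O bond of 11 and the C6 hemiketal collapses, which should give the β-hydroxy lactone ketone F1.
   - MsCl/Et3N converts it into the mesylate F2, which eliminates under the same conditions to the butenolide ketone F3.
   - Urea–H2O2 with CSA in MeOH turns the ketone into the α-methoxy hydroperoxide 12. This then needs only the forward, precedented ring closure (Et2NH, CF3CH2OH) to reach 13.

2. **Step 4.**
   - Risk: ketene dimerisation may outrun the cycloaddition. Proton transfer in a dipolar intermediate may divert material to C-acylation. Population of both O–C rotamers of the 1,1-disubstituted enol ether may erode facial selectivity.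
   - Fallback, from 3 back to the route at 7: the same ketene is released without amine and at low temperature. Mono-tert-butyl malonate is converted with (COCl)2 into tert-butyl 3-chloro-3-oxopropanoate F4, and with Me3SiCHN2 into tert-butyl 4-diazo-3-oxobutanoate F5.
   - Irradiation of F5 (365 nm) in toluene at −30 °C in the presence of 3 triggers a Wolff rearrangement. This feeds 6 slowly into the same [2+2] cycloaddition. The C4 diastereomers of 7 remain separable because of the auxiliary.

3. **Step 6.**
   - Risk: formation of the alkoxy radical may be slow at the crowded tertiary carbinol. Peroxyl radicals may autoxidise the benzylic C–H bonds of the auxiliary.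
   - Fallback, from 8 back to the route at 13: the ring strain is spent on a halide and the peroxide comes from H2O2. Ring-opening chlorination of 8 (AgNO3 cat., K2S2O8, NCS, CH2Cl2–H2O) should give the γ-chloro ketone F6.
   - Et3N eliminates it to the (E)-enoate ketone F7, and urea–H2O2 with CSA in MeOH gives the α-methoxy hydroperoxide F8.
   - Et2NH in CF3CH2OH closes the methoxy dioxane ester F9 through a chair with the ester arm and C4–CH3 equatorial and O4 axial (3,4-cis).
   - The conditions of step 7 then remove the auxiliary and the tert-butyl group and lactonise to 13.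

**Further compounds**
F1 | step 8 | (5S)-4-hydroxy-5-methyl-5-(2-oxopropyl)dihydrofuran-2(3H)-one, C3 epimers | CC(=O)C[C@]1(C)OC(=O)CC1O
F2 | step 8 | (2S)-2-methyl-5-oxo-2-(2-oxopropyl)tetrahydrofuran-3-yl methanesulfonate, C3 epimers | CC(=O)C[C@]1(C)OC(=O)CC1OS(C)(=O)=O
F3 | step 8 | (S)-5-methyl-5-(2-oxopropyl)furan-2(5H)-one | CC(=O)C[C@]1(C)OC(=O)C=C1
F4 | step 4 | tert-butyl 3-chloro-3-oxopropanoate | CC(C)(C)OC(=O)CC(=O)Cl
F5 | step 4 | tert-butyl 4-diazo-3-oxobutanoate | CC(C)(C)OC(=O)CC(=O)C=[N+]=[N-]
F6 | step 6 | tert-butyl (4S)-3-chloro-4-methyl-6-oxo-4-{1-(2,4,6-triisopropylphenyl)ethoxy}heptanoate, C3 epimers | CC(=O)C[C@](C)(OC(C)c1c(C(C)C)cc(C(C)C)cc1C(C)C)C(Cl)CC(=O)OC(C)(C)C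
F7 | step 6 | tert-butyl (E)-4-methyl-6-oxo-4-{1-(2,4,6-triisopropylphenyl)ethoxy}hept-2-enoate, C4 configured as in 8 | CC(=O)C[C@](C)(OC(C)c1c(C(C)C)cc(C(C)C)cc1C(C)C)/C=C/C(=O)OC(C)(C)C
F8 | step 6 | tert-butyl (E)-6-hydroperoxy-6-methoxy-4-methyl-4-{1-(2,4,6-triisopropylphenyl)ethoxy}hept-2-enoate, C4 configured as in 8 | COC(C)(OO)C[C@](C)(OC(C)c1c(C(C)C)cc(C(C)C)cc1C(C)C)/C=C/C(=O)OC(C)(C)C
F9 | step 6 | tert-butyl 2-[(3S,4S)-6-methoxy-4,6-dimethyl-4-{1-(2,4,6-triisopropylphenyl)ethoxy}-1,2-dioxan-3-yl]acetate, C6 anomers | COC1(C)C[C@](C)(OC(C)c2c(C(C)C)cc(C(C)C)cc2C(C)C)[C@H](CC(=O)OC(C)(C)C)OO1
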